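**Route outline**

1. Retrosynthesis: the C9 and C14 ketones are rejoined as the C=C of a 1-alkyl-2,6,6-trimethylcyclohexene (ozonolysis in reverse). The C7–C8 bond is then cut (Wittig alkene, later saturated) into a C1–C7 dioxane aldehyde and the β-cyclogeranyl ylide from β-cyclocitral.
2. In the dioxane aldehyde the O1–C6 ring bond is cut to a C3 hydroperoxide and an epoxide on C6; the second epoxide carbon, with one extra silyloxymethyl carbon, is the later C7 aldehyde. C1 is carried as a vinyl group, the C3–O bond comes from a carbinol by SN2, and the C2–C3 bond from an aldehyde plus a (Z)-crotyl unit.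
3. Enabling feature: C6, the fully substituted carbon of the 1,2-dioxane (bonded to O1, CH3, ring C5H2 and chain C7H2), lies across C4–C5 from the peroxy carbon C3, so a C3–OOH reaches it through a six-membered transition state. C6 with its methyl, C5 and C4 is the C3/C4/C5 segment of geraniol, whose 2,3-epoxide places a stereodefined, acid-activatable C–O bond on C6. The C9/C14 1,6-diketone is the ozonolysis image of the trimethylcyclohexene ring of β-cyclocitral.
4. Forward order: epoxide on geraniol, chain shortened to an aldehyde, crotylation, hydroperoxide by displacement, then closure of the 1,2-dioxane (the only ring of the target). The arm is trimmed to the C7 aldehyde, the carbocycle is attached by Wittig reaction and diimide reduction, and ozone opens it last.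
5. Stereochemistry: C6 from the Sharpless epoxidation followed by stereospecific inversion in the ring closure; C2 and C3 from reagent-controlled syn crotylboration followed by SN2 inversion at C3; C2 is never enolized.

Key step: step 7

Remark: atoms are numbered as in the target (C1 ester carbon, C2 methyl-bearing carbon, C3 and C6 the dioxane carbons, O2 on C3, O1 on C6, C7–C15 the side chain). CIP descriptors are given for the compound named and can differ from those of the target while the spatial arrangement is unchanged. The olefination product is expected as an E/Z mixture that is carried on unseparated, since both isomers give the same reduced compound.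

**Route**

Step 1
Reactants: 1 geraniol, (2E)-3,7-dimethylocta-2,6-dien-1-ol
Product: 2 (2S,3S)-2,3-epoxygeraniol, [(2S,3S)-3-methyl-3-(4-methylpent-3-en-1-yl)oxiran-2-yl]methanol
Conditions: Ti(OiPr)4 (5 mol%), L-(+)-diethyl tartrate (7 mol%), t-BuOOH, 4 Å molecular sieves, CH2Cl2, −20 °C
Reagents that add atoms: tert-butyl hydroperoxide, CC(C)(C)OO
Why: Sharpless asymmetric epoxidation, in which the titanium tartrate complex binds the allylic alcohol and the hydroperoxide and delivers oxygen to the alkene face dictated by L-(+)-tartrate, should give the (2S,3S)-epoxide (future C6 and C7) and leave the unbound 6,7-alkene untouched.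

Step 2
Reactants: 2 (2S,3S)-2,3-epoxygeraniol
Product: 3 (2S,3S)-2,3-epoxygeranyl tert-butyldimethylsilyl ether
Conditions: TBSCl, imidazole, DMF, 0 °C to rt
Reagents that add atoms: tert-butyldimethylsilyl chloride, CC(C)(C)[Si](C)(C)Cl
Why: Imidazole-promoted silylation of the primary alcohol blocks Payne rearrangement and removes the only hydroxyl that could later compete with the hydroperoxide for the epoxide; no stereocentre is touched.

Step 3
Reactants: 3 (2S,3S)-2,3-epoxygeranyl tert-butyldimethylsilyl ether
Product: 5 epoxy aldehyde 3-[(2S,3S)-3-(tert-butyldimethylsilyloxymethyl)-2-methyloxiran-2-yl]propanal, via secondary ozonide 4 (not isolated)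
Conditions: O3, CH2Cl2, −78 °C; then PPh3, −78 °C to rt
Reagents that add atoms: ozone, [O-][O+]=O
Why: Ozonolysis (Criegee mechanism) of the only remaining alkene followed by reductive cleavage of the ozonide with PPh3 should release the aldehyde and acetone, the epoxide and silyl ether being inert to ozone.

Step 4
Reactants: 5 epoxy aldehyde; 6 cis-but-2-ene
Product: 10 syn homoallylic alcohol (3R,4R)-6-[(2S,3S)-3-(tert-butyldimethylsilyloxymethyl)-2-methyloxiran-2-yl]-3-methylhex-1-en-4-ol, via (Z)-crotylpotassium 7 (not isolated), via (Z)-crotyldiisopinocampheylborane 8 (not isolated), via borinate adduct 9 (not isolated)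
Conditions: 6, KOtBu, n-BuLi, THF, −78 to −45 °C; (−)-Ipc2BOMe [from (+)-α-pinene], −78 °C; BF3·OEt2, −78 °C; 5, −78 °C; then 3 M NaOH, 30% H2O2, 0 °C to rt; chromatography on Et3N-deactivated silica
Reagents that add atoms: none
Why: Brown asymmetric crotylboration, in which the Z-crotylborane adds through a closed chair (Zimmerman–Traxler type) transition state that turns Z geometry into the syn relationship while the isopinocampheyl groups from (+)-α-pinene select the aldehyde face giving the (R)-carbinol (future C3) and hence the (R)-methyl centre (future C2), the remote epoxide centres having no say; BF3·OEt2 is consumed by the borate at −78 °C and the basic work-up avoids acid that would close the γ,δ-epoxy alcohol to a tetrahydrofuran.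

Step 5
Reactants: 10 syn homoallylic alcohol
Product: 11 methanesulfonate of 10, (3R,4R)-6-[(2S,3S)-3-(tert-butyldimethylsilyloxymethyl)-2-methyloxiran-2-yl]-3-methylhex-1-en-4-yl methanesulfonate
Conditions: MsCl, Et3N, CH2Cl2, 0 °C; used without delay
Reagents that add atoms: methanesulfonyl chloride, CS(=O)(=O)Cl
Why: O-sulfonylation of the secondary alcohol with retention at C3 installs a leaving group under basic conditions that the epoxide, the silyl ether and the vinyl group tolerate.

Step 6
Reactants: 11 methanesulfonate
Product: 12 hydroperoxy epoxide (2S,3S)-2-(tert-butyldimethylsilyloxymethyl)-3-[(3S,4R)-3-hydroperoxy-4-methylhex-5-en-1-yl]-3-methyloxirane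
Conditions: 50% aq. H2O2 (large excess), KOH, MeOH/THF, 0 °C to rt
Reagents that add atoms: hydrogen peroxide, OO
Why: SN2 displacement of a secondary methanesulfonate by the hydroperoxide anion (an alpha-effect nucleophile of low basicity), the classical alkaline hydrogen peroxide route to secondary alkyl hydroperoxides, should invert C3 and convert the syn alcohol derivative into the anti hydroperoxide, while under base the peroxy anion does not open the epoxide at its fully substituted carbon.

Step 7
Reactants: 12 hydroperoxy epoxide
Product: 13 3,6-cis 1,2-dioxane carbinol (1S)-2-(tert-butyldimethylsilyloxy)-1-[(3R,6S)-6-[(2R)-but-3-en-2-yl]-3-methyl-1,2-dioxan-3-yl]ethan-1-ol (butenyl group and carbinol arm on the same ring face)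
Conditions: (±)-10-camphorsulfonic acid (0.1 equiv), CH2Cl2, 0 °C to rt
Reagents that add atoms: none
Why: Protonation of the epoxide oxygen polarizes the C6–O bond of the trisubstituted oxirane so that positive charge builds on the fully substituted carbon, and the terminal oxygen of the C3 hydroperoxide, held three carbons away, attacks that carbon from the side opposite the departing oxygen to form the O1–C6 bond. The closest known reaction type is the acid-promoted intramolecular opening of epoxides (and oxetanes) by hydroperoxides to 1,2-dioxanes, the peroxide counterpart of epoxy alcohol cyclizations to cyclic ethers. The 1,2-dioxane closes in the 6-exo-tet mode; the 7-endo attack at the secondary epoxide carbon is the longer closure and runs against the polarization. C6 is set stereospecifically by inversion of the (S) oxirane carbon to the (R) peroxy carbon, C2 and C3 are not involved, and the new carbinol carbon simply keeps the oxirane configuration (it is deleted in step 12). The step needs attack at the tertiary carbon without a free carbocation, which the three-carbon tether, the catalytic amount of acid in a non-ionizing solvent at low temperature, and the absence of any other nucleophile (the only other oxygen is a silyl ether) should secure.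

Step 8
Reactants: 13 dioxane carbinol
Product: 15 dioxane aldehyde (2S)-2-[(3S,6R)-6-[(1S)-2-(tert-butyldimethylsilyloxy)-1-hydroxyethyl]-6-methyl-1,2-dioxan-3-yl]propanal, via secondary ozonide 14 (not isolated)
Conditions: O3, CH2Cl2, −78 °C; then Me2S, −78 °C to rt
Reagents that add atoms: ozone, [O-][O+]=O
Why: Ozonolysis of the terminal vinyl group with neutral reductive work-up should give the aldehyde, since the dialkyl peroxide ring is inert to ozone and to Me2S and the neutral conditions avoid epimerization at C2 and β-elimination of the peroxide.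

Step 9
Reactants: 15 dioxane aldehyde
Product: 16 dioxane acid (2S)-2-[(3S,6R)-6-[(1S)-2-(tert-butyldimethylsilyloxy)-1-hydroxyethyl]-6-methyl-1,2-dioxan-3-yl]propanoic acid
Conditions: NaClO2, NaH2PO4, 2-methylbut-2-ene, t-BuOH/H2O, 0 °C to rt
Reagents that add atoms: sodium chlorite (NaClO2), [Na+].[O-]Cl=O
Why: Pinnick oxidation takes the aldehyde to the acid at about pH 4, conditions under which the C2 centre does not epimerize, the peroxide is not reduced and the secondary alcohol is not oxidized.

Step 10
Reactants: 16 dioxane acid
Product: 17 methyl ester, methyl (2S)-2-[(3S,6R)-6-[(1S)-2-(tert-butyldimethylsilyloxy)-1-hydroxyethyl]-6-methyl-1,2-dioxan-3-yl]propanoate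
Conditions: TMSCHN2, toluene/MeOH, 0 °C
Reagents that add atoms: trimethylsilyldiazomethane, C[Si](C)(C)C=[N+]=[N-]
Why: O-methylation of the carboxylic acid by the diazoalkane proceeds under essentially neutral conditions, so no base is present that could epimerize C2 or open the β-peroxy ester.

Step 11
Reactants: 17 methyl ester
Product: 18 diol, methyl (2S)-2-[(3S,6R)-6-[(1S)-1,2-dihydroxyethyl]-6-methyl-1,2-dioxan-3-yl]propanoate
Conditions: HF·pyridine, pyridine/THF, 0 °C to rt
Reagents that add atoms: none
Why: Fluoride-driven desilylation under buffered, weakly acidic conditions removes the primary silyl ether without the basicity of ammonium fluorides that could trigger β-elimination of the peroxide.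

Step 12
Reactants: 18 diol
Product: 19 dioxane ester aldehyde, methyl (2S)-2-[(3S,6R)-6-formyl-6-methyl-1,2-dioxan-3-yl]propanoate
Conditions: NaIO4, THF/pH 7 buffer, 0 °C to rt
Reagents that add atoms: none
Why: Periodate glycol cleavage through the cyclic periodate ester excises the former geraniol C1 as formaldehyde and leaves the C7 aldehyde on a carbon without hydrogen, so the C6 centre cannot epimerize.

Step 13
Reactants: 20 β-cyclocitral, 2,6,6-trimethylcyclohex-1-ene-1-carbaldehyde
Product: 21 β-cyclogeraniol, (2,6,6-trimethylcyclohex-1-en-1-yl)methanol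
Conditions: NaBH4, MeOH, 0 °C
Reagents that add atoms: none
Why: Borohydride 1,2-reduction of the hindered conjugated aldehyde gives the allylic alcohol.

Step 14
Reactants: 21 β-cyclogeraniol
Product: 22 β-cyclogeranyltriphenylphosphonium bromide, [(2,6,6-trimethylcyclohex-1-en-1-yl)methyl]triphenylphosphonium bromide
Conditions: PPh3·HBr, MeOH, rt
Reagents that add atoms: triphenylphosphine hydrobromide, Br.c1ccc(cc1)P(c1ccccc1)c1ccccc1
Why: Acid-promoted ionization of the allylic alcohol and capture of the allylic cation by triphenylphosphine is the standard preparation of this type of allylic Wittig salt.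

Step 15
Reactants: 19 dioxane ester aldehyde; 22 β-cyclogeranyltriphenylphosphonium bromide
Product: 24 dioxane diene, methyl (2S)-2-[(3S,6R)-6-methyl-6-[(E)-2-(2,6,6-trimethylcyclohex-1-en-1-yl)ethenyl]-1,2-dioxan-3-yl]propanoate (E isomer drawn; Z isomer expected alongside), via phosphorus ylide 23 (not isolated)
Conditions: 22, n-BuLi (slightly less than 1 equiv relative to 22), THF, −78 to 0 °C; then 19, −78 to 0 °C
Reagents that add atoms: none
Why: Wittig olefination of the aldehyde with the preformed, base-free allylic ylide forms the C7=C8 bond at low temperature, where the ylide is too weak a base to deprotonate the ester at C2.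

Step 16
Reactants: 24 dioxane diene
Product: 25 cyclohexenylethyl dioxane ester, methyl (2S)-2-[(3S,6S)-6-methyl-6-[2-(2,6,6-trimethylcyclohex-1-en-1-yl)ethyl]-1,2-dioxan-3-yl]propanoate (C6 is formally S only because the CIP ranks of its two CH2 arms swap)
Conditions: KO2CN=NCO2K (excess, in portions), AcOH, MeOH/CH2Cl2, 0 °C to rt
Reagents that add atoms: none
Why: Diimide reduction transfers two hydrogens in a concerted, metal-free step to the disubstituted alkene only, because the tetrasubstituted ring alkene is too hindered and the O–O bond is not attacked; excess reagent is planned because the alkene is flanked by a quaternary carbon.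

Step 17
Reactants: 25 cyclohexenylethyl dioxane ester
Product: 27 Diacarperoxide B, methyl (2S)-2-[(3S,6R)-6-(4,4-dimethyl-3,8-dioxononyl)-6-methyl-1,2-dioxan-3-yl]propanoate, via α-methoxy hydroperoxide 26 (not isolated)
Conditions: O3, CH2Cl2/MeOH, −78 °C; then Me2S, −78 °C to rt
Reagents that add atoms: ozone, [O-][O+]=O
Why: Ozonolysis of the electron-rich tetrasubstituted ring alkene, with methanol trapping the carbonyl oxide and Me2S reducing the adduct, unmasks the C9 and C14 ketones without touching the dioxane, the ester or any stereocentre.

**Compound list**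

1 | geraniol, (2E)-3,7-dimethylocta-2,6-dien-1-ol | CC(C)=CCC/C(C)=C/CO | starting material
2 | (2S,3S)-2,3-epoxygeraniol | CC(C)=CCC[C@]1(C)O[C@H]1CO | intermediate
3 | (2S,3S)-2,3-epoxygeranyl tert-butyldimethylsilyl ether | CC(C)=CCC[C@]1(C)O[C@H]1CO[Si](C)(C)C(C)(C)C | intermediate
4 | secondary ozonide of 3 (1,2,4-trioxolane at the former 6,7-alkene, epimers at the acetal carbon, not isolated) | CC1(C)OC(CC[C@]2(C)O[C@H]2CO[Si](C)(C)C(C)(C)C)OO1 | intermediate
5 | epoxy aldehyde, 3-[(2S,3S)-3-(tert-butyldimethylsilyloxymethyl)-2-methyloxiran-2-yl]propanal | O=CCC[C@]1(C)O[C@H]1CO[Si](C)(C)C(C)(C)C | intermediate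
6 | cis-but-2-ene | C/C=C\C | starting material
7 | (Z)-crotylpotassium (not isolated) | C/C=C\C[K] | intermediate
8 | (Z)-crotyldiisopinocampheylborane, isopinocampheyl groups from (+)-α-pinene (not isolated) | C/C=C\CB([C@@H]1C[C@@H]2C[C@@H](C2(C)C)[C@H]1C)[C@@H]1C[C@@H]2C[C@@H](C2(C)C)[C@H]1C | intermediate
9 | diisopinocampheylborinate of 10 (not isolated) | C=C[C@@H](C)[C@H](OB([C@@H]1C[C@@H]2C[C@@H](C2(C)C)[C@H]1C)[C@@H]1C[C@@H]2C[C@@H](C2(C)C)[C@H]1C)CC[C@]1(C)O[C@H]1CO[Si](C)(C)C(C)(C)C | intermediate
10 | syn homoallylic alcohol, (3R,4R)-6-[(2S,3S)-3-(tert-butyldimethylsilyloxymethyl)-2-methyloxiran-2-yl]-3-methylhex-1-en-4-ol | C=C[C@@H](C)[C@H](O)CC[C@]1(C)O[C@H]1CO[Si](C)(C)C(C)(C)C | intermediate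
11 | methanesulfonate of 10 (3R,4R) | C=C[C@@H](C)[C@H](OS(C)(=O)=O)CC[C@]1(C)O[C@H]1CO[Si](C)(C)C(C)(C)C | intermediate
12 | hydroperoxy epoxide, (2S,3S)-2-(tert-butyldimethylsilyloxymethyl)-3-[(3S,4R)-3-hydroperoxy-4-methylhex-5-en-1-yl]-3-methyloxirane | C=C[C@@H](C)[C@@H](OO)CC[C@]1(C)O[C@H]1CO[Si](C)(C)C(C)(C)C | intermediate
13 | 3,6-cis dioxane carbinol, (1S)-2-(tert-butyldimethylsilyloxy)-1-[(3R,6S)-6-[(2R)-but-3-en-2-yl]-3-methyl-1,2-dioxan-3-yl]ethan-1-ol | C=C[C@@H](C)[C@@H]1CC[C@](C)([C@@H](O)CO[Si](C)(C)C(C)(C)C)OO1 | intermediate
14 | secondary ozonide of 13 (1,2,4-trioxolane at the former vinyl group, not isolated) | C1(OCOO1)[C@@H](C)[C@@H]2CC[C@](C)([C@@H](O)CO[Si](C)(C)C(C)(C)C)OO2 | intermediate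
15 | dioxane aldehyde, (2S)-2-[(3S,6R)-6-[(1S)-2-(tert-butyldimethylsilyloxy)-1-hydroxyethyl]-6-methyl-1,2-dioxan-3-yl]propanal | O=C[C@@H](C)[C@@H]1CC[C@](C)([C@@H](O)CO[Si](C)(C)C(C)(C)C)OO1 | intermediate
16 | dioxane acid, (2S)-2-[(3S,6R)-6-[(1S)-2-(tert-butyldimethylsilyloxy)-1-hydroxyethyl]-6-methyl-1,2-dioxan-3-yl]propanoic acid | OC(=O)[C@@H](C)[C@@H]1CC[C@](C)([C@@H](O)CO[Si](C)(C)C(C)(C)C)OO1 | intermediate
17 | methyl ester of 16 | COC(=O)[C@@H](C)[C@@H]1CC[C@](C)([C@@H](O)CO[Si](C)(C)C(C)(C)C)OO1 | intermediate
18 | diol, methyl (2S)-2-[(3S,6R)-6-[(1S)-1,2-dihydroxyethyl]-6-methyl-1,2-dioxan-3-yl]propanoate | COC(=O)[C@@H](C)[C@@H]1CC[C@](C)([C@@H](O)CO)OO1 | intermediate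
19 | dioxane ester aldehyde, methyl (2S)-2-[(3S,6R)-6-formyl-6-methyl-1,2-dioxan-3-yl]propanoate | COC(=O)[C@@H](C)[C@@H]1CC[C@](C)(C=O)OO1 | intermediate
20 | β-cyclocitral, 2,6,6-trimethylcyclohex-1-ene-1-carbaldehyde | CC1=C(C=O)C(C)(C)CCC1 | starting material
21 | β-cyclogeraniol, (2,6,6-trimethylcyclohex-1-en-1-yl)methanol | CC1=C(CO)C(C)(C)CCC1 | intermediate
22 | β-cyclogeranyltriphenylphosphonium bromide | CC1=C(C[P+](c2ccccc2)(c2ccccc2)c2ccccc2)C(C)(C)CCC1.[Br-] | intermediate
23 | β-cyclogeranylidene triphenylphosphorane (not isolated) | CC1=C(C=P(c2ccccc2)(c2ccccc2)c2ccccc2)C(C)(C)CCC1 | intermediate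
24 | dioxane diene, methyl (2S)-2-[(3S,6R)-6-methyl-6-[(E)-2-(2,6,6-trimethylcyclohex-1-en-1-yl)ethenyl]-1,2-dioxan-3-yl]propanoate | COC(=O)[C@@H](C)[C@@H]1CC[C@](C)(/C=C/C2=C(C)CCCC2(C)C)OO1 | intermediate
25 | cyclohexenylethyl dioxane ester, methyl (2S)-2-[(3S,6S)-6-methyl-6-[2-(2,6,6-trimethylcyclohex-1-en-1-yl)ethyl]-1,2-dioxan-3-yl]propanoate | COC(=O)[C@@H](C)[C@@H]1CC[C@](C)(CCC2=C(C)CCCC2(C)C)OO1 | intermediate
26 | α-methoxy hydroperoxide from 25 (C14 regioisomer drawn; the C9 regioisomer behaves alike; not isolated) | COC(=O)[C@@H](C)[C@@H]1CC[C@](C)(CCC(=O)C(C)(C)CCCC(C)(OC)OO)OO1 | intermediate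
27 | Diacarperoxide B, methyl (2S)-2-[(3S,6R)-6-(4,4-dimethyl-3,8-dioxononyl)-6-methyl-1,2-dioxan-3-yl]propanoate | COC(=O)[C@@H](C)[C@@H]1CC[C@](C)(CCC(=O)C(C)(C)CCCC(C)=O)OO1 | target

**Step count**

Total step count: 17. Longest linear sequence: 15 steps (steps 1–12 and 15–17 from geraniol); steps 13 and 14 form the short branch from β-cyclocitral.

**Steps most likely to fail**

1. Step 6 (hydroperoxide displacement).
 - What may go wrong: substitution at the β-branched secondary carbon is slow, so elimination of methanesulfonate across C2–C3 toward a conjugated diene can outrun it. The secondary hydroperoxide, once formed, can also decay under hydroxide or be alkylated a second time.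
 - Fallback, from methanesulfonate 11 back to hydroperoxide 12: free H2O2 is replaced by a mono-protected hydroperoxide in a dipolar aprotic solvent. 2-Methoxyprop-2-yl hydroperoxide F1, made by ozonolysis of 2,3-dimethylbut-2-ene in methanol, is alkylated by 11 with CsOH·H2O in DMF at 0 °C to rt, again with inversion at C3. This gives the mixed peroxyketal F2, a dialkyl peroxide that has no acidic O–H and cannot be alkylated twice. Brief treatment with aqueous acetic acid in THF then hydrolyses the ketal and returns the route to 12; any 13 already formed at this stage is simply the product of the next step.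

2. Step 7 (key cyclization).
 - What may go wrong: the protonated epoxide may ionize to a tertiary cation before the peroxide oxygen attacks, which would erode the configuration at C6 or lead to hydride-shift rearrangement to a carbonyl compound. Acid may also cleave the silyl ether.
 - Fallback, from methanesulfonate 11 back to dioxane carbinol 13: the order of the two C–O bond formations is reversed, so the epoxide is opened intermolecularly by a large excess of nucleophile and the ring is closed under base. Anhydrous ethereal H2O2 with catalytic H3PMo12O40 (phosphomolybdic acid) should open the epoxide at the fully substituted carbon with inversion (the known molybdenum-catalysed perhydrolysis of epoxides to β-hydroxy hydroperoxides). This gives the tertiary hydroperoxide secondary alcohol F3, which still carries the C3 methanesulfonate. KOtBu with 18-crown-6 in THF at 0 °C then deprotonates the hydroperoxide selectively (it is far more acidic than the neighbouring alcohol), and the peroxy anion displaces the methanesulfonate 6-exo-tet with inversion at C3 (the known intramolecular alkylation of hydroperoxides). The same bonds and configurations result, and the route is rejoined at 13.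

3. Step 15 (Wittig olefination).
 - What may go wrong: addition of the bulky allylic ylide to the aldehyde on a quaternary carbon may be slow, leaving time for the ylide to act as a base on the β-peroxy ester (ring-opening elimination across C2–C3) or to attack the O–O bond.
 - Fallback, from β-cyclogeraniol 21 and aldehyde 19 back to diene 24: the phosphorus ylide is replaced by a sulfone-based olefination. Mitsunobu reaction of 21 with 1-phenyl-1H-tetrazole-5-thiol (PPh3, diisopropyl azodicarboxylate, THF) gives the β-cyclogeranyl tetrazolyl sulfide F4. Oxidation with H2O2 and catalytic (NH4)6Mo7O24 in ethanol gives the β-cyclogeranyl tetrazolyl sulfone F5. Julia–Kocienski olefination of 19 with F5, with KN(SiMe3)2 added to the mixture of both partners in THF at −78 °C so that no strong base persists, should deliver 24 as an E/Z mixture, where the route is rejoined.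

**Further compounds**

F1 | step 6 | 2-methoxyprop-2-yl hydroperoxide | COC(C)(C)OO
F2 | step 6 | mixed peroxyketal, C3 2-methoxyprop-2-yl peroxide of the epoxy silyl ether | C=C[C@@H](C)[C@@H](OOC(C)(C)OC)CC[C@]1(C)O[C@H]1CO[Si](C)(C)C(C)(C)C
F3 | step 7 | tertiary hydroperoxide secondary alcohol bearing the C3 methanesulfonate | C=C[C@@H](C)[C@H](OS(C)(=O)=O)CC[C@@](C)(OO)[C@@H](O)CO[Si](C)(C)C(C)(C)C
F4 | step 15 | β-cyclogeranyl 1-phenyl-1H-tetrazol-5-yl sulfide | CC1=C(CSc2nnnn2-c2ccccc2)C(C)(C)CCC1
F5 | step 15 | β-cyclogeranyl 1-phenyl-1H-tetrazol-5-yl sulfone | CC1=C(CS(=O)(=O)c2nnnn2-c2ccccc2)C(C)(C)CCC1
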